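Numbering: carbocycle C1 (bears the sorboyl group), C2 (C=O), C3 (C–Me), C4 (enol carbon), C5 (Me, lactone O), C6 (fusion CH); lactone C7 (C=O), C8 (Me, N). Enabling feature: the lactone ring O–C7–C8–C6–C5 with its C5 methyl is, one unsaturation up, a 5-methyl-2-oxyfuran whose γ-terminus C5 is bonded to the oxygenated carbon C4. The C4–C5 acyloin bond is therefore a vinylogous aldol bond lying in the six-membered ring.
Retrosynthetic cuts, in order: N–fumaroyl amide, C1–sorboyl, C8–CH3, the C–H bonds at C6 and C8 (back to the C6=C8 enamide), C4–C5 (opens the carbocycle and rearomatises the lactone to a silyloxyfuran), C1–C6 (cross-coupling), C6=C8 (olefination).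
Forward: the butenolide ring is closed first by an intramolecular Horner–Wadsworth–Emmons reaction, brominated at C6 and joined there to the C1–C4 chain by Negishi coupling. Silylation makes the furan, hydride brings C4 to the aldehyde, the dearomative aldol closes the carbocycle, and the sorboyl and fumaroyl groups come last.
Stereochemistry: C5 comes from a BINOL–titanium catalyst in the ring closure (C4, transient, follows from the rotamer of the bound enal). C6 comes from syn hydrogenation on the convex, methyl-bearing face, reinforced by a chiral rhodium catalyst. C8 comes from enolate methylation on the same convex face, which leaves nitrogen on the concave face beside C1.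
Design points: no C6 ketone is ever made, since next to C1H2 it would enolise and close onto the cis C4 carbonyl to a 2-pyranone. C4 travels as a Weinreb amide so that no oxidant meets the furan. C4 stays a silyl ether until C8 is methylated, because only at that oxidation level is C1H2 non-acidic.

Key step: step 10

Assumption: the (R)-BINOL–titanium complex is taken to leave the Re face of the bound aldehyde open and the (S,S)-bisphospholane rhodium catalyst to give the S amino centre, as both do in their established uses; if either sense proves opposite, the mirror-image ligand is used and nothing else changes.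

Step 1
Reactants: 1 methyl 2-[(tert-butoxycarbonyl)amino]-2-(dimethoxyphosphoryl)acetate (racemic)
Product: 2 2-[(tert-butoxycarbonyl)amino]-2-(dimethoxyphosphoryl)acetic acid (racemic)
Conditions: LiOH (1.05 equiv), THF–H2O, 0 °C; then 1 M HCl to pH 3
Reagents that add atoms: lithium hydroxide, [Li+].[OH-]
Why: Selective saponification: hydroxide attacks the carboxylic ester much faster than the phosphonate methyl esters, so that one equivalent at 0 °C should free only the acid that is needed to tether the phosphonate.

Step 2
Reactants: 2 2-[(tert-butoxycarbonyl)amino]-2-(dimethoxyphosphoryl)acetic acid; 3 but-3-en-2-ol (racemic)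
Product: 4 but-3-en-2-yl 2-[(tert-butoxycarbonyl)amino]-2-(dimethoxyphosphoryl)acetate (mixture of diastereomers)
Conditions: DCC, DMAP (cat.), CH2Cl2, 0 °C to rt
Reagents that add atoms: none
Why: Steglich esterification of a secondary alcohol, which ties the phosphonoglycine unit (C7, C8, N) to the C5 oxygen so that the coming olefination is a five-membered ring closure; both stereocentres are inconsequential because they are lost later.

Step 3
Reactants: 4 but-3-en-2-yl 2-[(tert-butoxycarbonyl)amino]-2-(dimethoxyphosphoryl)acetate
Product: 6 tert-butyl (5-methyl-2-oxo-2,5-dihydrofuran-3-yl)carbamate (racemic at C5; H at C6), via aldehyde ester 5 (not isolated)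
Conditions: O3, CH2Cl2, −78 °C, then Me2S; aqueous wash, solvent switch; DBU, MeCN, 0 °C
Reagents that add atoms: none
Why: Ozonolysis of the terminal alkene unmasks the C6 aldehyde and an intramolecular Horner–Wadsworth–Emmons reaction forms C6=C8, an aldehyde being the carbonyl class on which this phosphonate is reliable and the ring enforcing the geometry with C5 and C7 cis.

Step 4
Reactants: 6 tert-butyl (5-methyl-2-oxo-2,5-dihydrofuran-3-yl)carbamate
Product: 7 tert-butyl (4-bromo-5-methyl-2-oxo-2,5-dihydrofuran-3-yl)carbamate (racemic at C5; Br at C6)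
Conditions: NBS, CH2Cl2, 0 °C, dark; then Et3N
Reagents that add atoms: N-bromosuccinimide, O=C1CCC(=O)N1Br
Why: Electrophilic β-bromination of a dehydroamino acid derivative: the enamide carbon C6 takes up bromine, and the amine base tautomerises the α-bromo N-acylimine back to the conjugated bromo enamide, while the dark and the low temperature suppress radical attack at C5–H.

Step 5
Reactants: 8 methyl 2-methyl-3-oxobutanoate (methyl 2-methylacetoacetate)
Product: 9 methyl (E)-3-methoxy-2-methylbut-2-enoate
Conditions: HC(OMe)3, H2SO4 (cat.), MeOH, rt to 50 °C; distillation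
Reagents that add atoms: trimethyl orthoformate, COC(OC)OC
Why: Acid-catalysed enol ether formation by way of the dimethyl ketal; as with acetoacetates the E isomer, with the C1 methyl cis to the ester carbonyl, should prevail, which is the geometry the ring closure needs.

Step 6
Reactants: 9 methyl (E)-3-methoxy-2-methylbut-2-enoate
Product: 10 (E)-N,3-dimethoxy-N,2-dimethylbut-2-enamide
Conditions: MeNH(OMe)·HCl, iPrMgCl, THF, −20 to 0 °C
Reagents that add atoms: N,O-dimethylhydroxylamine hydrochloride, CNOC.Cl
Why: Weinreb amide formation by aminolysis with the hard chloromagnesium amide, which should attack the ester carbonyl rather than the methoxy-bearing β-carbon.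

Step 7
Reactants: 7 tert-butyl (4-bromo-5-methyl-2-oxo-2,5-dihydrofuran-3-yl)carbamate; 10 (E)-N,3-dimethoxy-N,2-dimethylbut-2-enamide
Product: 13 tert-butyl {4-[(E)-2-methoxy-4-[methoxy(methyl)amino]-3-methyl-4-oxobut-2-enyl]-5-methyl-2-oxo-2,5-dihydrofuran-3-yl}carbamate (racemic at C5), via lithium dienolate 11 (not isolated), via chlorozinc reagent 12 (not isolated)
Conditions: 10, LiN(iPr)2, THF, −78 °C; ZnCl2, −78 to 0 °C; then 7, Pd(PPh3)4 (5 mol %), THF, rt to 45 °C (12 in threefold excess)
Reagents that add atoms: none
Why: Negishi coupling: the carbonyl-directed base removes a proton of the cis C1 methyl, transmetalation gives the allylic zinc reagent, and zerovalent palladium, after insertion into the activated C6–Br bond, couples it through the unhindered C1 terminus because the other terminus C3 is fully substituted; the excess reagent covers the N–H and the acidic C1H2 of the product.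

Step 8
Reactants: 13 tert-butyl {4-[(E)-2-methoxy-4-[methoxy(methyl)amino]-3-methyl-4-oxobut-2-enyl]-5-methyl-2-oxo-2,5-dihydrofuran-3-yl}carbamate
Product: 14 3-(Boc-amino)-2-(tert-butyldimethylsilyloxy)-5-methylfuran bearing the (E)-2-methoxy-3-methyl-4-[methoxy(methyl)amino]-4-oxobut-2-enyl chain at the 4-position
Conditions: TBSOTf (1.15 equiv), Et3N, CH2Cl2, 0 °C
Reagents that add atoms: tert-butyldimethylsilyl triflate, CC(C)(C)[Si](C)(C)OS(=O)(=O)C(F)(F)F
Why: Soft enolisation of a butenolide with silyl triflate and amine: O-silylation of the lactone carbonyl followed by loss of the C5 proton gives the aromatic 2-silyloxyfuran, the thermodynamic sink among the possible silyl dienolates, and erases the racemic C5 centre; brief contact at 0 °C with little excess triflate should spare the Boc group.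

Step 9
Reactants: 14 silyloxyfuran Weinreb amide
Product: 15 3-(Boc-amino)-2-(tert-butyldimethylsilyloxy)-5-methylfuran bearing the (E)-2-methoxy-3-methyl-4-oxobut-2-enyl chain (C1H2 cis to CHO) at the 4-position
Conditions: iBu2AlH (2.3 equiv), THF, −78 °C; aq. potassium sodium tartrate
Reagents that add atoms: none
Why: Hydride reduction of a Weinreb amide, which stops at the aldehyde level because the carbonyl is released only on the neutral tartrate work-up; one equivalent of hydride is spent on N–H, and the furan, the carbamate and the enol ether are inert.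

Step 10
Reactants: 15 silyloxyfuran aldehyde
Product: 16 (4S,5S)-bicyclic α-(Boc-amino)butenolide: ring C1H2–C2(OMe)=C3(Me)–C4H(OTBS)–C5(Me)–C6 fused through C5–C6 to the lactone O–C7(=O)–C8(NHBoc)=C6, OTBS cis to the C5 methyl
Conditions: Ti(OiPr)4 (20 mol %), (R)-BINOL (40 mol %), 4 Å molecular sieves, Et2O, 0.01 M, −20 °C; aq. NaHCO3, Et3N-washed silica
Reagents that add atoms: none
Why: Proposed new method: the BINOL–titanium Lewis acid binds the aldehyde oxygen, the furan adds through its vinylogous terminus C5 to C4, and silicon passes from the O-silylated butenolide cation to the titanium aldolate, which frees the catalyst and leaves the carbinol masked as its TBS ether; the closest known reaction type is the intermolecular catalytic asymmetric vinylogous Mukaiyama aldol reaction of 2-silyloxyfurans, 5-methyl ones that give quaternary γ-carbons included, and the new element is the tethered, ring-closing version on a β-alkoxy enal. The carbocycle closes in the 6-(enolendo)-exo-trig mode with the geometry of a Bradsher-type ortho cyclisation, the cis C2=C3 bond holding C4 over C5 (a trans isomer can equilibrate through the push–pull system, and only the cis form can close). C5 is set by the catalyst: the tether couples the two π faces, so the aldehyde face left open by the ligand (Re) fixes the furan face and hence 5S. C4 is set by the substrate: the bound enal reacts as its s-trans rotamer, because the s-cis form would press the O–Ti unit against C1H2 and under the furan, and this puts the oxygen on the side of the C5 methyl (4S). The step needs site selectivity for C5 over C8, which is equally close to the tether and would also close a six-membered ring; the larger frontier coefficient at the γ-terminus, the bulk of the NHBoc group on C8 and the gain of the conjugated α-amido butenolide should secure it. It also needs the γ-oxygenated enol ether to survive, which the mild alkoxide Lewis acid, the in situ silylation and the acyloxy group on C5, which disfavours ionisation at C4, should allow.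

Step 11
Reactants: 16 (4S,5S)-bicyclic α-(Boc-amino)butenolide
Product: 17 (4S,5S,6R,8S)-cis-fused saturated lactone: as 16 but with H at C6 and at C8, both cis to the C5 methyl
Conditions: [Rh(cod)((S,S)-Me-BPE)]OTf (5 mol %), H2 (20 bar), THF, 30 °C
Reagents that add atoms: none
Why: Asymmetric hydrogenation of a tetrasubstituted α-enamide with a cationic rhodium bisphospholane catalyst: only the alkene that carries the chelating carbamate is reduced (the enol ether cannot chelate, and a homogeneous catalyst avoids hydrogenolysis of the allylic C5–O bond), and syn addition should take place on the convex face that carries the C5 methyl, because C2–C4 of the half-chair carbocycle fold under the other face and the (S,S) ligand favours the S amino centre, which sets 6R and a provisional 8S; the equatorial C4 silyloxy group lies below the butenolide plane, points away from the alkene and plays no directing part.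

Step 12
Reactants: 17 (4S,5S,6R,8S)-cis-fused saturated lactone
Product: 19 (4S,5S,6R,8S)-C8-methyl lactone: C8 bears CH3 (cis to C6–H and C5–CH3) and NHBoc (cis to C1), via dilithio dianion 18 (not isolated)
Conditions: LiN(iPr)2 (2.3 equiv), THF–DMPU, −78 to −40 °C; MeI, −78 °C; then H2O
Reagents that add atoms: iodomethane, CI
Why: Alkylation of the dianion of an N-Boc amino lactone: the planar enolate of the cis-fused bicycle should take up MeI on the convex face, anti to C1 on the adjacent C6, so that the new methyl is cis to C6–H and C5–CH3 and nitrogen is left on the concave face (8S), carbon reacting faster than the carbamate anion; the step is placed here because C1H2 is not acidic while C4 is still at the alcohol level.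

Step 13
Reactants: 19 (4S,5S,6R,8S)-C8-methyl lactone
Product: 20 (4S,5S,6R,8S)-C4 carbinol: as 19 with OH in place of OTBS
Conditions: nBu4NF, THF, 0 °C to rt
Reagents that add atoms: none
Why: Fluoride-induced cleavage of the silyl ether under basic, non-acidic conditions, which the γ-hydroxy enol ether product requires; the C4 alkoxide is trans to the lactone carbonyl across the ring and cannot translactonise.

Step 14
Reactants: 20 (4S,5S,6R,8S)-C4 carbinol
Product: 21 (5S,6R,8S)-vinylogous ester: C4 ketone conjugated with C3(Me)=C2(OMe)
Conditions: (nPr4N)RuO4 (5 mol %), NMO, 4 Å molecular sieves, CH2Cl2, rt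
Reagents that add atoms: none
Why: Ley–Griffith oxidation of the allylic alcohol under neutral conditions turns the labile γ-hydroxy enol ether into a robust vinylogous ester and removes the auxiliary C4 stereocentre.

Step 15
Reactants: 21 (5S,6R,8S)-vinylogous ester
Product: 22 (5S,6R,8S)-2-methyl-1,3-dione, drawn as C2 ketone and C4 enol
Conditions: 1 M HCl, THF, rt
Reagents that add atoms: water, O
Why: Acid hydrolysis of a vinylogous ester by addition of water at C2 and loss of methanol, the reverse of dione enol ether formation; dilute aqueous acid at room temperature should leave the Boc group and the hindered lactone intact.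

Step 16
Reactants: 23 (2E,4E)-hexa-2,4-dienoic acid (sorbic acid)
Product: 25 (2E,4E)-N-methoxy-N-methylhexa-2,4-dienamide, via sorboyl imidazolide 24 (not isolated)
Conditions: CDI, CH2Cl2, rt; then MeNH(OMe)·HCl
Reagents that add atoms: N,O-dimethylhydroxylamine hydrochloride, CNOC.Cl
Why: Weinreb amide formation through the acyl imidazolide, mild enough to keep both E double bonds.

Step 17
Reactants: 22 (5S,6R,8S)-2-methyl-1,3-dione; 25 (2E,4E)-N-methoxy-N-methylhexa-2,4-dienamide
Product: 27 (5S,6R,8S)-N-Boc amine carrying the (2E,4E)-hexa-2,4-dienoyl group at C1, drawn as the hydrogen-bonded exocyclic enol, via trilithio trianion 26 (not isolated)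
Conditions: 22, LiN(iPr)2 (3.4 equiv), THF–DMPU, −78 to −20 °C; 25, −78 to 0 °C; cold 1 M HCl to pH 3
Reagents that add atoms: none
Why: γ-Acylation of a β-diketone polyanion with a Weinreb amide: once the enol and N–H protons are gone the last equivalent of base can only take a C1 proton (C5 is quaternary and C3 carries none), the terminal carbanion is the most nucleophilic site, and the ketone is released only on work-up so that the more acidic tricarbonyl product cannot quench unreacted anion; C1 is sp2 in the enolised product, so no stereocentre arises.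

Step 18
Reactants: 27 (5S,6R,8S)-N-Boc sorboyl compound; 28 fumaryl chloride ((E)-but-2-enedioyl dichloride)
Product: 31 sorbicillactone A, via ammonium trifluoroacetate 29 (not isolated), via fumaramoyl chloride 30 (not isolated)
Conditions: TFA–CH2Cl2 (1:4), 0 °C, evaporate; 28 (5 equiv), iPr2NEt, CH2Cl2, −40 °C; then H2O–THF, 0 °C; acidify to pH 2
Reagents that add atoms: water, O
Why: Acidolysis of the Boc group, N-acylation with a large excess of the bis(acid chloride) and hydrolysis of the remaining acyl chloride (and of any enol esters) should give the fumaramic acid directly; the amine is set free only in the presence of base, where the tricarbonyl is an unreactive enolate, so that acylation should outrun condensation of nitrogen with the neighbouring C1 acyl carbonyl, and no stereocentre is touched.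

Compound list
1 | methyl 2-[(tert-butoxycarbonyl)amino]-2-(dimethoxyphosphoryl)acetate | COC(=O)C(NC(=O)OC(C)(C)C)P(=O)(OC)OC | starting material
2 | 2-[(tert-butoxycarbonyl)amino]-2-(dimethoxyphosphoryl)acetic acid | OC(=O)C(NC(=O)OC(C)(C)C)P(=O)(OC)OC | intermediate
3 | but-3-en-2-ol | C=CC(C)O | starting material
4 | but-3-en-2-yl 2-[(tert-butoxycarbonyl)amino]-2-(dimethoxyphosphoryl)acetate | C=CC(C)OC(=O)C(NC(=O)OC(C)(C)C)P(=O)(OC)OC | intermediate
5 | 1-oxopropan-2-yl 2-[(tert-butoxycarbonyl)amino]-2-(dimethoxyphosphoryl)acetate | O=CC(C)OC(=O)C(NC(=O)OC(C)(C)C)P(=O)(OC)OC | intermediate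
6 | tert-butyl (5-methyl-2-oxo-2,5-dihydrofuran-3-yl)carbamate | CC1OC(=O)C(NC(=O)OC(C)(C)C)=C1 | intermediate
7 | tert-butyl (4-bromo-5-methyl-2-oxo-2,5-dihydrofuran-3-yl)carbamate | CC1OC(=O)C(NC(=O)OC(C)(C)C)=C1Br | intermediate
8 | methyl 2-methyl-3-oxobutanoate | COC(=O)C(C)C(C)=O | starting material
9 | methyl (E)-3-methoxy-2-methylbut-2-enoate | C/C(OC)=C(C)\C(=O)OC | intermediate
10 | (E)-N,3-dimethoxy-N,2-dimethylbut-2-enamide | C/C(OC)=C(C)\C(=O)N(C)OC | intermediate
11 | lithium dienolate of 10 | [Li+].C=C(OC)C(C)=C([O-])N(C)OC | intermediate
12 | [(E)-2-methoxy-4-[methoxy(methyl)amino]-3-methyl-4-oxobut-2-enyl]zinc chloride | Cl[Zn]C/C(OC)=C(C)\C(=O)N(C)OC | intermediate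
13 | tert-butyl {4-[(E)-2-methoxy-4-[methoxy(methyl)amino]-3-methyl-4-oxobut-2-enyl]-5-methyl-2-oxo-2,5-dihydrofuran-3-yl}carbamate | CC1OC(=O)C(NC(=O)OC(C)(C)C)=C1C/C(OC)=C(C)\C(=O)N(C)OC | intermediate
14 | silyloxyfuran Weinreb amide | Cc1oc(O[Si](C)(C)C(C)(C)C)c(NC(=O)OC(C)(C)C)c1C/C(OC)=C(C)\C(=O)N(C)OC | intermediate
15 | silyloxyfuran aldehyde (precursor of the key step) | Cc1oc(O[Si](C)(C)C(C)(C)C)c(NC(=O)OC(C)(C)C)c1C/C(OC)=C(C)\C=O | intermediate
16 | (4S,5S)-bicyclic α-(Boc-amino)butenolide, C4 OTBS cis to C5 methyl | C1C(OC)=C(C)[C@H](O[Si](C)(C)C(C)(C)C)[C@@]2(C)OC(=O)C(NC(=O)OC(C)(C)C)=C12 | intermediate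
17 | (4S,5S,6R,8S)-cis-fused saturated lactone | C1C(OC)=C(C)[C@H](O[Si](C)(C)C(C)(C)C)[C@@]2(C)OC(=O)[C@@H](NC(=O)OC(C)(C)C)[C@@H]12 | intermediate
18 | dilithio dianion of 17 (lactone enolate and carbamate anion) | [Li+].[Li+].C1C(OC)=C(C)[C@H](O[Si](C)(C)C(C)(C)C)[C@@]2(C)OC([O-])=C([N-]C(=O)OC(C)(C)C)[C@@H]12 | intermediate
19 | (4S,5S,6R,8S)-C8-methyl lactone | C1C(OC)=C(C)[C@H](O[Si](C)(C)C(C)(C)C)[C@@]2(C)OC(=O)[C@@](C)(NC(=O)OC(C)(C)C)[C@@H]12 | intermediate
20 | (4S,5S,6R,8S)-C4 carbinol | C1C(OC)=C(C)[C@H](O)[C@@]2(C)OC(=O)[C@@](C)(NC(=O)OC(C)(C)C)[C@@H]12 | intermediate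
21 | (5S,6R,8S)-vinylogous ester | C1C(OC)=C(C)C(=O)[C@@]2(C)OC(=O)[C@@](C)(NC(=O)OC(C)(C)C)[C@@H]12 | intermediate
22 | (5S,6R,8S)-2-methyl-1,3-dione (C2 ketone, C4 enol) | C1C(=O)C(C)=C(O)[C@@]2(C)OC(=O)[C@@](C)(NC(=O)OC(C)(C)C)[C@@H]12 | intermediate
23 | sorbic acid | C/C=C/C=C/C(=O)O | starting material
24 | (2E,4E)-1-(imidazol-1-yl)hexa-2,4-dien-1-one | C/C=C/C=C/C(=O)n1ccnc1 | intermediate
25 | (2E,4E)-N-methoxy-N-methylhexa-2,4-dienamide | C/C=C/C=C/C(=O)N(C)OC | intermediate
26 | trilithio trianion of 22 (C1=C2 and C3=C4 bis-enolate, carbamate anion) | [Li+].[Li+].[Li+].C1=C([O-])C(C)=C([O-])[C@@]2(C)OC(=O)[C@@](C)([N-]C(=O)OC(C)(C)C)[C@@H]12 | intermediate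
27 | (5S,6R,8S)-N-Boc C1-sorboyl compound | C/C=C/C=C/C(O)=C1/C(=O)C(C)=C(O)[C@@]2(C)OC(=O)[C@@](C)(NC(=O)OC(C)(C)C)[C@@H]12 | intermediate
28 | fumaryl chloride | O=C(Cl)/C=C/C(=O)Cl | starting material
29 | C8 ammonium trifluoroacetate | C/C=C/C=C/C(O)=C1/C(=O)C(C)=C(O)[C@@]2(C)OC(=O)[C@@](C)([NH3+])[C@@H]12.[O-]C(=O)C(F)(F)F | intermediate
30 | C8 N-[(E)-4-chloro-4-oxobut-2-enoyl] amide | C/C=C/C=C/C(O)=C1/C(=O)C(C)=C(O)[C@@]2(C)OC(=O)[C@@](C)(NC(=O)/C=C/C(=O)Cl)[C@@H]12 | intermediate
31 | sorbicillactone A | C/C=C/C=C/C(O)=C1/C(=O)C(C)=C(O)[C@@]2(C)OC(=O)[C@@](C)(NC(=O)/C=C/C(=O)O)[C@@H]12 | target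

Total step count: 18. Longest linear sequence: 15 steps (steps 1–4, 7–15, 17 and 18).

Steps most likely to fail

**Step 10 (the labelled step).** Enantiofacial discrimination may be weak or turnover may stall. The vinylogous formate holds titanium firmly but is a poor electrophile. A ligand-free, silyl-cation-catalysed closure, attack through C8, or addition of the carbamate nitrogen to C2 can then compete. The fallback replaces asymmetric catalysis by resolution and uses known chemistry.
- Setting out from 15, the closure is run as an ordinary silyl triflate-catalysed Mukaiyama aldol addition with silyl transfer (TBSOTf 5 mol %, 2,6-di-tert-butyl-4-methylpyridine, CH2Cl2, −78 °C).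
- This should give 16 as the racemate, that is together with the mirror-image silyl ether F1.
- The enantiomers are separated by preparative chromatography on a chiral stationary phase, and the route is rejoined at 16.

**Step 7.** Proton transfer from N–H, C5–H and the doubly activated C1H2 of the product may consume the zinc reagent. Coupling may also drift to the C3 terminus or scramble the alkene geometry. The fallback reverses the polarity and works under neutral Stille conditions.
- From 7, (Bu3Sn)2 and Pd(PPh3)4 in toluene at 90 °C should give the 4-tributylstannyl butenolide F2.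
- From 10, Wohl–Ziegler bromination (NBS, AIBN, PhCF3, reflux) should give the allylic bromide F3.
- Pd2(dba)3 with AsPh3 in THF at 50 °C then joins the vinylstannane to the primary terminus of the allyl unit, and the route is rejoined at 13.

**Step 17.** The trianion may form incompletely or stay insoluble. Acylation may occur on oxygen, or the carbanion may add in a conjugate sense to the dienamide. The fallback makes the bond by aldol addition and adjusts the oxidation level afterwards.
- From 22, through 26, addition to (2E,4E)-hexa-2,4-dienal at −78 °C should give the dienyl carbinol F4, a mixture at C1 and at the carbinol carbon.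
- MnO2 in CH2Cl2 then oxidises this doubly allylic alcohol, and the route is rejoined at 27.

Further compounds
F1 | step 10 | (4R,5R)-enantiomer of 16 | C1C(OC)=C(C)[C@@H](O[Si](C)(C)C(C)(C)C)[C@]2(C)OC(=O)C(NC(=O)OC(C)(C)C)=C12
F2 | step 7 | tert-butyl [5-methyl-2-oxo-4-(tributylstannyl)-2,5-dihydrofuran-3-yl]carbamate | CCCC[Sn](CCCC)(CCCC)C1=C(NC(=O)OC(C)(C)C)C(=O)OC1C
F3 | step 7 | (E)-4-bromo-N,3-dimethoxy-N,2-dimethylbut-2-enamide | BrC/C(OC)=C(C)\C(=O)N(C)OC
F4 | step 17 | 22 bearing a (2E,4E)-1-hydroxyhexa-2,4-dienyl group at C1 | C/C=C/C=C/C(O)C1C(=O)C(C)=C(O)[C@@]2(C)OC(=O)[C@@](C)(NC(=O)OC(C)(C)C)[C@@H]12
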